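The C6 (unit B)–C8 (unit A) biaryl bond is the disconnection on which the route rests. C8 of unit A lies between the oxygen-bearing carbons C7 and C8a of an orcinol-type benzene ring whose methyl sits at C5. That ring is therefore carried as 5-methylcyclohexane-1,3-dione, with C8 as its doubly activated C2. One palladium-catalysed enolate arylation joins this carbon to C6 of a finished 7-benzyloxy-6-bromo-4-methoxy-5-methylcoumarin. Dehydrogenation then creates the tetra-ortho-substituted biaryl as a symmetrical resorcinol, on which the second pyranone can close in only one way.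

Key step: step 6

Remark: the target has no stereocentre and its biaryl axis carries no descriptor, so the axis is made racemic. Unit B is the 7-oxygenated 4-methoxy-5-methylcoumarin joined through C6 (unprimed locants); unit A is the 4,7-dimethoxy-5-methylcoumarin joined through C8 (primed locants).

Step 1
Reactants: 1 2-bromo-1,5-dimethoxy-3-methylbenzene
Product: 2 1-(3-bromo-4,6-dimethoxy-2-methylphenyl)ethanone
Conditions: AcCl (1.2 equiv), SnCl4 (1.2 equiv), CH2Cl2, 0 °C to rt
Reagents that add atoms: acetyl chloride, CC(=O)Cl
Why: Friedel–Crafts acylation should enter the free position ortho to the methyl group and para to a methoxy group, because the only other free carbon is wedged between two methoxy groups, and SnCl4 is mild enough not to cleave the ethers or shift the bromine.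

Step 2
Reactants: 2 1-(3-bromo-4,6-dimethoxy-2-methylphenyl)ethanone
Product: 3 1-(3-bromo-4,6-dihydroxy-2-methylphenyl)ethanone
Conditions: BBr3 (3.5 equiv), CH2Cl2, −78 °C to rt; then H2O
Reagents that add atoms: none
Why: Lewis-acid cleavage of aryl methyl ethers by BBr3 frees both oxygens, which then differ through the hydrogen bond of the ortho one to the acetyl group, while the ketone and the aryl bromide are inert to the reagent in the cold.

Step 3
Reactants: 3 1-(3-bromo-4,6-dihydroxy-2-methylphenyl)ethanone
Product: 4 1-(4-benzyloxy-3-bromo-6-hydroxy-2-methylphenyl)ethanone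
Conditions: BnBr (1.05 equiv), K2CO3 (1.1 equiv), acetone, 50 °C
Reagents that add atoms: benzyl bromide, BrCc1ccccc1
Why: Williamson etherification with one equivalent of halide should alkylate only the more acidic hydroxyl para to the acetyl group, the ortho hydroxyl being tied up in a hydrogen bond to the carbonyl oxygen.

Step 4
Reactants: 4 1-(4-benzyloxy-3-bromo-6-hydroxy-2-methylphenyl)ethanone
Product: 6 7-benzyloxy-6-bromo-4-hydroxy-5-methylcoumarin, via ethyl keto ester 5 (not isolated)
Conditions: NaH (4 equiv), (EtO)2CO, toluene, 110 °C; then aq. HCl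
Reagents that add atoms: diethyl carbonate, CCOC(=O)OCC
Why: Claisen condensation of the ketone enolate with the carbonate, followed by lactonization of the phenoxide onto the new ester (6-exo-trig acyl substitution), is the standard passage from 2-hydroxyacetophenones to 4-hydroxycoumarins and closes the pyranone of unit B.

Step 5
Reactants: 6 7-benzyloxy-6-bromo-4-hydroxy-5-methylcoumarin
Product: 7 7-benzyloxy-6-bromo-4-methoxy-5-methylcoumarin
Conditions: Me2SO4 (1.2 equiv), K2CO3, acetone, reflux
Reagents that add atoms: dimethyl sulfate, COS(=O)(=O)OC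
Why: O-alkylation of the vinylogous acid with the hard electrophile dimethyl sulfate under K2CO3 in acetone should give the 4-methoxycoumarin as the main isomer, any 2-methoxychromone being removed by chromatography.

Step 6
Reactants: 7 7-benzyloxy-6-bromo-4-methoxy-5-methylcoumarin; 8 5-methylcyclohexane-1,3-dione
Product: 9 2-(7-benzyloxy-4-methoxy-5-methyl-2-oxochromen-6-yl)-5-methylcyclohexane-1,3-dione
Conditions: Pd(OAc)2 (5 mol%), XPhos (10 mol%), K3PO4 (3 equiv), 8 (1.5 equiv), 1,4-dioxane, 100 °C; then aq. HCl to pH 2
Reagents that add atoms: none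
Why: Zerovalent palladium generated from Pd(OAc)2 and XPhos inserts into the C6–Br bond of 7, the potassium enolate of 8 replaces bromide on the divalent palladium aryl, and reductive elimination from the carbon-bound enolate forms the bond between C6 of unit B and C2 of the dione, the future C6–C8' biaryl bond. The closest known reaction type is the palladium-catalysed alpha-arylation of cyclic 1,3-diketones with 2,6-disubstituted aryl bromides under bulky dialkylbiarylphosphine ligands and K3PO4. No ring is closed, because the carbocycle of unit A arrives preformed and only has to be aromatized in step 7. The single stereogenic carbon of the enolized product (C5 of the dione ring) is formed racemic under no control and disappears on aromatization. The step needs one C-arylation at C2 and a defined site on unit B: C2 is the only doubly activated carbon of the symmetrical dione, the product is a crowded, fully enolized vinylogous acid held as its unreactive potassium salt so that it is not arylated again, and the position on unit B is dictated by the bromine carried from 1. Anhydrous K3PO4 in dioxane is too poor a nucleophile to open the lactone or displace the 4-methoxy group.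

Step 7
Reactants: 9 2-(7-benzyloxy-4-methoxy-5-methyl-2-oxochromen-6-yl)-5-methylcyclohexane-1,3-dione
Product: 10 7-benzyloxy-6-(2,6-dihydroxy-4-methylphenyl)-4-methoxy-5-methylcoumarin
Conditions: Pd(O2CCF3)2 (10 mol%), 2-(dimethylamino)pyridine (20 mol%), TsOH (40 mol%), O2 (1 atm), DMSO, 80 °C
Reagents that add atoms: none
Why: Palladium-catalysed aerobic dehydrogenation of a cyclohexenone to a phenol applies because the enol of 9 is a 3-hydroxycyclohex-2-enone, so that palladation at C4 of the dione ring and beta-hydride elimination from C5 remove one molecule of hydrogen, the 2-arylresorcinol appears as the aromatic tautomer, and O2 returns zerovalent palladium to the divalent state without any halogenating or hydrogen-transfer agent that could touch C3 of the methoxycoumarin or the benzyl ether.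

Step 8
Reactants: 10 7-benzyloxy-6-(2,6-dihydroxy-4-methylphenyl)-4-methoxy-5-methylcoumarin
Product: 12 6-(3-acetyl-2,6-dihydroxy-4-methylphenyl)-7-benzyloxy-4-methoxy-5-methylcoumarin, via ketiminium chloride 11 (not isolated)
Conditions: MeCN (excess), ZnCl2, HCl (g), Et2O, 0 °C; then H2O, 60 °C
Reagents that add atoms: acetonitrile, CC#N; water, O
Why: In this Houben–Hoesch acylation the nitrilium electrophile attacks the resorcinol ring at one of its two symmetry-equivalent free carbons (ortho to one hydroxyl, para to the other), the iminium salt formed blocks a second acylation, and warm water hydrolyses it to the methyl ketone.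

Step 9
Reactants: 12 6-(3-acetyl-2,6-dihydroxy-4-methylphenyl)-7-benzyloxy-4-methoxy-5-methylcoumarin
Product: 13 6-(3-acetyl-2-hydroxy-6-methoxy-4-methylphenyl)-7-benzyloxy-4-methoxy-5-methylcoumarin
Conditions: Me2SO4 (1.05 equiv), K2CO3 (1.1 equiv), acetone, rt
Reagents that add atoms: dimethyl sulfate, COS(=O)(=O)OC
Why: Williamson methylation with one equivalent of dimethyl sulfate should take the free hydroxyl para to the acetyl group, the other one being deactivated by its hydrogen bond to the ketone, as in the classical selective 4-O-alkylation of 2,4-dihydroxyacetophenones.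

Step 10
Reactants: 13 6-(3-acetyl-2-hydroxy-6-methoxy-4-methylphenyl)-7-benzyloxy-4-methoxy-5-methylcoumarin
Product: 15 7-benzyloxy-4'-hydroxy-4,7'-dimethoxy-5,5'-dimethyl-6,8'-bicoumarin, via methyl keto ester 14 (not isolated)
Conditions: NaH (4 equiv), (MeO)2CO, toluene, 100 °C; then aq. HCl
Reagents that add atoms: dimethyl carbonate, COC(=O)OC
Why: The carbonate Claisen condensation and lactonization of step 4 closes the pyranone of unit A onto the chelated hydroxyl (6-exo-trig), the dimethyl ester being chosen so that the methoxide set free can only exchange the 4-methoxy group of unit B for itself, and the acidic work-up recloses the unit B lactone should it have been opened.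

Step 11
Reactants: 15 7-benzyloxy-4'-hydroxy-4,7'-dimethoxy-5,5'-dimethyl-6,8'-bicoumarin
Product: 16 7-benzyloxy-4,4',7'-trimethoxy-5,5'-dimethyl-6,8'-bicoumarin
Conditions: Me2SO4 (1.2 equiv), K2CO3, acetone, reflux
Reagents that add atoms: dimethyl sulfate, COS(=O)(=O)OC
Why: O-alkylation of the 4-hydroxycoumarin as in step 5 should give the 4'-methyl ether, the only acidic hydroxyl left in the molecule being the one that is methylated.

Step 12
Reactants: 16 7-benzyloxy-4,4',7'-trimethoxy-5,5'-dimethyl-6,8'-bicoumarin
Product: 17 7-hydroxy-4,4',7'-trimethoxy-5,5'-dimethyl-6,8'-bicoumarin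
Conditions: H2 (1 atm), Pd/C (10 %), EtOAc, rt
Reagents that add atoms: none
Why: Hydrogenolysis of the aryl benzyl ether over Pd/C at ambient pressure should free the 7-hydroxyl of unit B, while the C3–C4 double bonds, being enol ethers conjugated to the lactone carbonyls, and the methyl ethers are not reduced.

Compound list
1 | 2-bromo-1,5-dimethoxy-3-methylbenzene | COc1cc(OC)c(Br)c(C)c1 | starting material
2 | 1-(3-bromo-4,6-dimethoxy-2-methylphenyl)ethanone | COc1cc(OC)c(C(C)=O)c(C)c1Br | intermediate
3 | 1-(3-bromo-4,6-dihydroxy-2-methylphenyl)ethanone | CC(=O)c1c(O)cc(O)c(Br)c1C | intermediate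
4 | 1-(4-benzyloxy-3-bromo-6-hydroxy-2-methylphenyl)ethanone | CC(=O)c1c(O)cc(OCc2ccccc2)c(Br)c1C | intermediate
5 | ethyl 3-(4-benzyloxy-3-bromo-6-hydroxy-2-methylphenyl)-3-oxopropanoate (formed in the flask) | CCOC(=O)CC(=O)c1c(O)cc(OCc2ccccc2)c(Br)c1C | intermediate
6 | 7-benzyloxy-6-bromo-4-hydroxy-5-methylcoumarin | Oc1cc(=O)oc2cc(OCc3ccccc3)c(Br)c(C)c12 | intermediate
7 | 7-benzyloxy-6-bromo-4-methoxy-5-methylcoumarin | COc1cc(=O)oc2cc(OCc3ccccc3)c(Br)c(C)c12 | intermediate
8 | 5-methylcyclohexane-1,3-dione | CC1CC(=O)CC(=O)C1 | starting material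
9 | 2-(7-benzyloxy-4-methoxy-5-methyl-2-oxochromen-6-yl)-5-methylcyclohexane-1,3-dione (mainly enol; ring stereocentres undefined) | COc1cc(=O)oc2cc(OCc3ccccc3)c(C3C(=O)CC(C)CC3=O)c(C)c12 | intermediate
10 | 7-benzyloxy-6-(2,6-dihydroxy-4-methylphenyl)-4-methoxy-5-methylcoumarin | COc1cc(=O)oc2cc(OCc3ccccc3)c(-c3c(O)cc(C)cc3O)c(C)c12 | intermediate
11 | ketiminium chloride of 12 (formed in the flask) | COc1cc(=O)oc2cc(OCc3ccccc3)c(-c3c(O)cc(C)c(C(C)=[NH2+])c3O)c(C)c12.[Cl-] | intermediate
12 | 6-(3-acetyl-2,6-dihydroxy-4-methylphenyl)-7-benzyloxy-4-methoxy-5-methylcoumarin (racemic axis) | COc1cc(=O)oc2cc(OCc3ccccc3)c(-c3c(O)cc(C)c(C(C)=O)c3O)c(C)c12 | intermediate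
13 | 6-(3-acetyl-2-hydroxy-6-methoxy-4-methylphenyl)-7-benzyloxy-4-methoxy-5-methylcoumarin (racemic axis) | COc1cc(=O)oc2cc(OCc3ccccc3)c(-c3c(OC)cc(C)c(C(C)=O)c3O)c(C)c12 | intermediate
14 | methyl 3-[3-(7-benzyloxy-4-methoxy-5-methyl-2-oxochromen-6-yl)-2-hydroxy-4-methoxy-6-methylphenyl]-3-oxopropanoate (formed in the flask) | COC(=O)CC(=O)c1c(C)cc(OC)c(-c2c(OCc3ccccc3)cc3oc(=O)cc(OC)c3c2C)c1O | intermediate
15 | 7-benzyloxy-4'-hydroxy-4,7'-dimethoxy-5,5'-dimethyl-6,8'-bicoumarin (racemic axis) | COc1cc(=O)oc2cc(OCc3ccccc3)c(-c3c(OC)cc(C)c4c(O)cc(=O)oc34)c(C)c12 | intermediate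
16 | 7-benzyloxy-4,4',7'-trimethoxy-5,5'-dimethyl-6,8'-bicoumarin (racemic axis) | COc1cc(=O)oc2cc(OCc3ccccc3)c(-c3c(OC)cc(C)c4c(OC)cc(=O)oc34)c(C)c12 | intermediate
17 | 7-hydroxy-4,4',7'-trimethoxy-5,5'-dimethyl-6,8'-bicoumarin (CNP0113839.0; racemic axis) | COc1cc(C)c2c(OC)cc(=O)oc2c1-c1c(O)cc2oc(=O)cc(OC)c2c1C | target

Total step count: 12. Longest linear sequence: 12 steps (1 to 17); the dione 8 is bought.

Steps most likely to fail

Step 6. The catalytic cycle may stall after oxidative addition, with slow reductive elimination at the crowded enolate carbon and hydrodebromination of 7 taking over. The fallback takes the dione out of the palladium step. Setting out from 7, borylation with B2(OH)4 (Pd(OAc)2, XPhos, KOAc, ethanol, 80 °C) should give (7-benzyloxy-4-methoxy-5-methyl-2-oxochromen-6-yl)boronic acid F1. Boron-to-lead exchange with Pb(OAc)4 and catalytic Hg(OAc)2 in CHCl3 at 40 °C should then give (7-benzyloxy-4-methoxy-5-methyl-2-oxochromen-6-yl)lead triacetate F2. This aryllead reagent arylates 8 at C2 in CHCl3 with pyridine at 40 to 60 °C (Pinhey arylation), a ligand-coupling process that tolerates di-ortho-substituted aryl groups, and the route is rejoined at 9.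

Step 7. Palladation of the hindered, enolized dione may be incomplete, or the electron-rich resorcinol may be oxidized further under O2. The fallback oxidizes a preformed diene instead of the free dione. Setting out from 9, TMSOTf and Et3N in CH2Cl2 at 0 °C should give 7-benzyloxy-4-methoxy-5-methyl-6-[4-methyl-2,6-bis(trimethylsilyloxy)cyclohexa-1,5-dien-1-yl]coumarin F3. DDQ in dioxane at rt dehydrogenates this cyclohexadiene to the arene, 7-benzyloxy-4-methoxy-5-methyl-6-[4-methyl-2,6-bis(trimethylsilyloxy)phenyl]coumarin F4. Dilute HCl in THF removes the silyl groups and the route is rejoined at 10.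

Step 8. The benzyl ether may be lost or the 4-methoxy enol ether hydrolysed under HCl and ZnCl2 and during ketimine hydrolysis, or O-imidate formation may replace C-acylation. The fallback builds the second pyranone without an acetophenone. Setting out from 10, heating with one equivalent of bis(2,4,6-trichlorophenyl) malonate in bromobenzene at reflux should acylate a phenol oxygen and close the ring by C-acylation at the only free ortho carbon. The two hydroxyls and the two free carbons are equivalent, so this can give only 7-benzyloxy-4',7'-dihydroxy-4-methoxy-5,5'-dimethyl-6,8'-bicoumarin F5. Exhaustive methylation with Me2SO4 and K2CO3 in acetone then leads to 16, where the route is rejoined; 12, 13 and 15 are bypassed.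

Further compounds
F1 | step 6 | (7-benzyloxy-4-methoxy-5-methyl-2-oxochromen-6-yl)boronic acid | COc1cc(=O)oc2cc(OCc3ccccc3)c(B(O)O)c(C)c12
F2 | step 6 | (7-benzyloxy-4-methoxy-5-methyl-2-oxochromen-6-yl)lead triacetate | COc1cc(=O)oc2cc(OCc3ccccc3)c([Pb](OC(C)=O)(OC(C)=O)OC(C)=O)c(C)c12
F3 | step 7 | 7-benzyloxy-4-methoxy-5-methyl-6-[4-methyl-2,6-bis(trimethylsilyloxy)cyclohexa-1,5-dien-1-yl]coumarin | COc1cc(=O)oc2cc(OCc3ccccc3)c(C3=C(O[Si](C)(C)C)CC(C)C=C3O[Si](C)(C)C)c(C)c12
F4 | step 7 | 7-benzyloxy-4-methoxy-5-methyl-6-[4-methyl-2,6-bis(trimethylsilyloxy)phenyl]coumarin | COc1cc(=O)oc2cc(OCc3ccccc3)c(-c3c(O[Si](C)(C)C)cc(C)cc3O[Si](C)(C)C)c(C)c12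
F5 | step 8 | 7-benzyloxy-4',7'-dihydroxy-4-methoxy-5,5'-dimethyl-6,8'-bicoumarin | COc1cc(=O)oc2cc(OCc3ccccc3)c(-c3c(O)cc(C)c4c(O)cc(=O)oc34)c(C)c12
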